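**Assumption:** the target SMILES has no stereocentres or stereogenic double bonds and the 18-membered bis(bibenzyl) ring is conformationally mobile, so the compound is achiral and no enantiocontrol is needed.

Ring labels: A = 1,2,4-trisubstituted ring (OH, OAr, CH2); B = para-phenylene; C = meta-phenylene; D = 1,2,3-trisubstituted ring (OAr, OH, CH2).

## Retrosynthetic overview

1. Target ⇐ di-O-methyl ether 10 (global demethylation) ⇐ macrocyclic stilbene 9 (hydrogenation).
2. The 18-membered ring is the only ring formed; it is closed last, at the A–D ethylene bridge, by intramolecular McMurry coupling of seco-dialdehyde 8.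
3. The B–C ethylene bridge comes from Sonogashira coupling of aryl iodide 3 with terminal alkyne 6, then alkyne hydrogenation.
4. The A–O–B diaryl ether comes from Chan–Lam coupling of isovanillin with 4-iodophenylboronic acid.
5. The C–O–D diaryl ether comes from SNAr of 3-ethynylphenol on 2-fluoro-3-methoxybenzaldehyde; all four arenes are purchased.

## Route

**Step 1**
Reactants: 1, isovanillin (3-hydroxy-4-methoxybenzaldehyde); 2, 4-iodophenylboronic acid
Product: 3, 3-(4-iodophenoxy)-4-methoxybenzaldehyde
Conditions: Cu(OAc)2 (1 equiv), pyridine (5 equiv), 4 Å MS, CH2Cl2, air, rt, 48 h (2 equiv of 2)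
Reagents that add atoms: none beyond reactants 1 and 2 (the 4-iodophenyl group comes from 2)
Why: Chan–Lam oxidative O-arylation works at room temperature on guaiacol-type phenols and leaves both the aldehyde and the aryl iodide untouched; no stereocentre is formed.

**Step 2**
Reactants: 4, 2-fluoro-3-methoxybenzaldehyde; 5, 3-ethynylphenol
Product: 6, 2-(3-ethynylphenoxy)-3-methoxybenzaldehyde
Conditions: K2CO3 (2 equiv), DMF, 110 °C, N2
Reagents that add atoms: none beyond reactants 4 and 5
Why: SNAr displacement of a fluoride activated by the ortho-formyl group by the phenoxide; the non-enolisable aldehyde and the terminal aryl alkyne tolerate carbonate in DMF.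

**Step 3**
Reactants: 3, 3-(4-iodophenoxy)-4-methoxybenzaldehyde; 6, 2-(3-ethynylphenoxy)-3-methoxybenzaldehyde
Product: 7, 3-[4-({3-[(2-formyl-6-methoxyphenyl)oxy]phenyl}ethynyl)phenoxy]-4-methoxybenzaldehyde (diarylacetylene dialdehyde)
Conditions: PdCl2(PPh3)2 (3 mol%), CuI (5 mol%), Et3N/THF, rt, degassed
Reagents that add atoms: none
Why: Sonogashira coupling of an aryl iodide with a terminal alkyne proceeds at room temperature, tolerates both aldehydes, and fixes the B–C connectivity unambiguously (degassing suppresses Glaser dimerisation).

**Step 4**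
Reactants: 7, diarylacetylene dialdehyde
Product: 8, 3-[4-(2-{3-[(2-formyl-6-methoxyphenyl)oxy]phenyl}ethyl)phenoxy]-4-methoxybenzaldehyde (seco-dialdehyde with the B–C bibenzyl in place)
Conditions: H2 (1 atm), 10% Pd/C, Ph2S (cat.), EtOAc, rt
Reagents that add atoms: none (H2 adds hydrogen only)
Why: Sulfide-poisoned Pd/C hydrogenates the alkyne fully to the ethylene bridge while leaving the aromatic aldehydes unreduced; this gives the flexible chain needed for macrocyclisation.

**Step 5**
Reactants: 8, seco-dialdehyde
Product: 9, macrocyclic stilbene (isomarchantin C dimethyl ether with CH=CH in place of the A–D CH2CH2 bridge; E/Z mixture, both converge in step 6)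
Conditions: TiCl4, Zn, pyridine, THF, reflux; slow syringe-pump addition of 8 (final concentration ≤ 2 mM)
Reagents that add atoms: none
Why: Intramolecular McMurry reductive coupling of the two aryl aldehydes under high dilution closes the 18-membered ring; aryl methyl ethers and diaryl ethers are inert to low-valent titanium, and alkene geometry is irrelevant.

**Step 6**
Reactants: 9, macrocyclic stilbene
Product: 10, isomarchantin C di-O-methyl ether
Conditions: H2 (1–3 atm), 10% Pd/C, EtOAc, rt
Reagents that add atoms: none (H2 adds hydrogen only)
Why: Routine catalytic hydrogenation of the stilbene C=C; no hydrogenolysable groups are present and no stereocentre is created.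

**Step 7**
Reactants: 10, isomarchantin C di-O-methyl ether
Product: 11, isomarchantin C (target)
Conditions: BBr3 (6 equiv), CH2Cl2, −78 °C → rt; then MeOH/H2O
Reagents that add atoms: none (BBr3 removes the two methyl groups; work-up supplies H only)
Why: Lewis-acid cleavage of aryl methyl ethers by BBr3 is selective over diaryl ethers, which lack a carbon open to SN2 attack, so both phenols are released with the macrocycle intact.

## Compound list

1 | isovanillin (3-hydroxy-4-methoxybenzaldehyde) | COc1ccc(C=O)cc1O | starting material
2 | 4-iodophenylboronic acid | OB(O)c1ccc(I)cc1 | starting material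
3 | 3-(4-iodophenoxy)-4-methoxybenzaldehyde | COc1ccc(C=O)cc1Oc1ccc(I)cc1 | intermediate
4 | 2-fluoro-3-methoxybenzaldehyde | COc1cccc(C=O)c1F | starting material
5 | 3-ethynylphenol | Oc1cccc(C#C)c1 | starting material
6 | 2-(3-ethynylphenoxy)-3-methoxybenzaldehyde | COc1cccc(C=O)c1Oc1cccc(C#C)c1 | intermediate
7 | 3-[4-({3-[(2-formyl-6-methoxyphenyl)oxy]phenyl}ethynyl)phenoxy]-4-methoxybenzaldehyde | COc1ccc(C=O)cc1Oc1ccc(cc1)C#Cc1cccc(c1)Oc1c(OC)cccc1C=O | intermediate
8 | 3-[4-(2-{3-[(2-formyl-6-methoxyphenyl)oxy]phenyl}ethyl)phenoxy]-4-methoxybenzaldehyde | COc1ccc(C=O)cc1Oc1ccc(cc1)CCc1cccc(c1)Oc1c(OC)cccc1C=O | intermediate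
9 | macrocyclic stilbene (A–D didehydro isomarchantin C dimethyl ether, E/Z mixture) | COc1ccc2cc1Oc1ccc(cc1)CCc1cccc(c1)Oc1c(OC)cccc1C=C2 | intermediate
10 | isomarchantin C di-O-methyl ether | COc1ccc2cc1Oc1ccc(cc1)CCc1cccc(c1)Oc1c(OC)cccc1CC2 | intermediate
11 | isomarchantin C | Oc1ccc2cc1Oc1ccc(cc1)CCc1cccc(c1)Oc1c(O)cccc1CC2 | target

## Summary

Total step count: 7 (steps 1 and 2 are parallel fragment syntheses).
Longest linear sequence: 6 steps (1 or 2 → 3 → 4 → 5 → 6 → 7).

Three steps most likely to fail, with fallbacks:

1. **Step 5 (McMurry macrocyclisation)** — risk of oligomers or pinacol products. Fallback: reduce 8 to the diol (NaBH4), convert to the bis(benzyl bromide) (PBr3), and close the ring by intramolecular Wurtz-type C(sp3)–C(sp3) coupling (Na/tetraphenylethylene, THF, high dilution). This gives 10 directly.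
2. **Step 2 (SNAr with a free alkyne on a fluoride flanked by CHO and OMe)** — risk of sluggish substitution or alkyne side reactions in hot base. Fallback: run the SNAr with 3-iodophenol to give 2-(3-iodophenoxy)-3-methoxybenzaldehyde, then install the alkyne afterwards by Sonogashira coupling with trimethylsilylacetylene and K2CO3/MeOH desilylation to reach 6.
3. **Step 1 (Chan–Lam coupling)** — risk of low conversion or protodeboronation with the ortho-methoxy phenol. Fallback: SNAr of isovanillin with 1-fluoro-4-nitrobenzene (K2CO3, DMF), then nitro reduction (Fe/NH4Cl) and Sandmeyer iodination (NaNO2/H+, KI) to reach 3.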